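All runs were generated by integration with constants of no real substance; scatter was added.

Read the earlier runs as a ladder of waiting times before reckoning any yield.

| flask | starting material | reagent | scavenger | temperature | remark | time |
|---|---|---|---|---|---|---|
| elm | 0.14 M | 0.40 equiv | 0.80 equiv | −15 °C | run made earlier |  |
| cedar | 0.14 M | 0.60 equiv | 0.80 equiv | 18 °C | run made earlier |  |
| oak | 0.070 M | 0.80 equiv | 0.80 equiv | −15 °C | run made earlier |  |
| Thursday's | 0.14 M | 0.800 equiv | 0.800 equiv | 30 °C |  | 25 d |
| Tuesday's | 0.14 M | 0.800 equiv | 0.800 equiv | 0 °C |  | 25 d |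
| Monday's | 0.14 M | 0.800 equiv | 0.800 equiv | −30 °C |  | 25 d |

- elm (time / d: mono adduct / %, starting material / %): 60.0: 37.9, 60.3; 120: 38.9, 62.4; 200: 38.8, 60.5; 250: 37.1, 61.3; 300: 40.0, 59.8
- cedar (time / d: mono adduct / %, starting material / %): 5.00: 54.0, 42.1; 15.0: 52.3, 42.1; 25.0: 52.3, 44.5; 40.0: 51.5, 42.0; 50.0: 52.0, 44.5
- oak (time / d: mono adduct / %, starting material / %): 60.0: 72.3, 23.7; 120: 73.4, 22.5; 200: 74.5, 21.3; 250: 72.5, 23.7; 300: 70.9, 22.1

(readings scatter by 1 percentage point)



1. the flask with the highest amount of mono adduct, in percent of the starting material charged ("all alike" if they lie within 1.5 percentage points) (Thursday's / Tuesday's / Monday's / all alike)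
2. final mono adduct, as a percentage of the starting material charged, in Thursday's
3. final mono adduct, as a percentage of the starting material charged, in Tuesday's
4. final mono adduct, as a percentage of the starting material charged, in Monday's

Cedar at 18 °C was already flat at its first reading, 5.00 d, and elm and oak at −15 °C were flat at 60.0 d, so I took these times as upper limits on the wait. Spreading their ratio evenly over temperature, I put the limit at 2.03 d for Thursday's, 19.4 d for Tuesday's and 186 d for Monday's. The first two are shorter than the 25 d allowed, so I expected plateaus there, but Monday's limit is longer, and the readings promised nothing for that flask.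

A flat run is one number, so I replaced each curve by its mean. Cedar gave mono adduct M of 52.4% and starting material S of 43.0%, which leaves a missing part b of 4.54%. Oak gave 72.7%, 22.7% and 4.62%. But b is a small difference of readings with a scatter of 1 percentage point, so the last figure printed for it, and for K below, is noise. M plus two b came to 61.5% in cedar and 81.9% in oak, close to their charges, so I treated the reagent as the limiting reagent, with two of it in each unit of b.

Cedar then gave 0.0711 and oak 0.0198 for the sharing number K, which is S times b divided by the square of M. Spread over temperature in the same way, K became 0.113, 0.0354 and 0.0111. With the two balances, my mono adduct was 56.8% for Thursday's, 67.6% for Tuesday's and 74.6% for Monday's.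

The forecast, which differs a little from mine, said 58%, 67% and 73%, with Monday's highest, and warned that Monday's “may be unfinished, which widens the low side”.

The flasks gave 59.1%, 68.9% and 74.9%, with Monday's highest.

    starting material + reagent → mono adduct + released group (k = 2.82 L mol⁻¹ h⁻¹, Ea = 51.0 kJ mol⁻¹)
    reagent + mono adduct → double product + released group (k = 0.171 L mol⁻¹ h⁻¹, Ea = 75.0 kJ mol⁻¹)
    reagent + double product → triple product + released group (k = 0.0732 L mol⁻¹ h⁻¹, Ea = 61.0 kJ mol⁻¹)
    starting material + released group ⇌ idle adduct, settled at all times (K = 11.8 L mol⁻¹, ΔH = −8.00 kJ mol⁻¹)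
    scavenger + released group → scavenged by-product (k = 18.4 L mol⁻¹ h⁻¹, Ea = 61.0 kJ mol⁻¹)
    mono adduct + released group → side product (k = 0.265 L mol⁻¹ h⁻¹, Ea = 70.0 kJ mol⁻¹)
    (constants at 0 °C)

Monday's still held 1.17% of its reagent at 25.0 d, yet at 250 d its mono adduct stood at 75.1%. For Thursday's, the sharing number had given 56.8% against the 59.1% found. I carried it to the same flask at 45 °C, where K became 0.202 and the balances gave 50.4%, and that flask held 53.3% mono adduct.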